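The cyclopentane that joins the two spiro centres is disconnected at C(pinane‑2)–CH2 and C(dione‑2)–CH(iPr): a radical [3+2] annulation of a homoprenyl radical across the tetrasubstituted Knoevenagel alkene of nopinone and the cyclic trione. In one operation this forms both bonds, closes ring B, creates the isopropyl group and sets three stereocentres next to the chiral‑pool pinane. It exploits the fact that the dione carbon must sit on the hindered gem‑dimethyl‑bridge face of pinane C‑2: that is only possible if this carbon is already bonded (as C=C) while the new carbon enters from the open face. The precursor is the flat alkylidene trione plus 5‑bromo‑2‑methylpent‑2‑ene.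

Key step: step 6

Remark: (1R,5R)-(+)-β-pinene is taken as purchasable (it can otherwise be made from (+)-α-pinene), and the enolisable triones are each written as one tautomer.

Step 1
Reactants: 1 methyl 2-methylpropanoate
Product: 2 methyl 2,2-dimethyl-3-oxopentanoate
Conditions: LDA, THF, −78 °C; then added to EtCOCl, −78 °C → rt
Reagents that add atoms: propanoyl chloride, CCC(Cl)=O
Why: Claisen-type C-acylation of the lithium enolate of an α,α-disubstituted ester by an acid chloride should be clean, because the product has no proton between its carbonyl groups and cannot quench unreacted enolate.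

Step 2
Reactants: 2 methyl 2,2-dimethyl-3-oxopentanoate
Product: 3 methyl 2,2,4-trimethyl-3,5-dioxohexanoate
Conditions: LDA, THF, −78 °C; MeC(O)N(OMe)Me, −78 → 0 °C; aq. HCl
Reagents that add atoms: N-methoxy-N-methylacetamide, CC(=O)N(C)OC
Why: The ethyl CH2 is the only enolisable position of 2, and C-acylation of its lithium enolate with a Weinreb amide stops at the stable tetrahedral adduct, so neither proton transfer from the 1,3-diketone nor double addition should occur.

Step 3
Reactants: 3 methyl 2,2,4-trimethyl-3,5-dioxohexanoate
Product: 4 3,5-dihydroxy-2,4,4-trimethylcyclohexa-2,5-dien-1-one (dienol form of 2,2,4-trimethylcyclohexane-1,3,5-trione)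
Conditions: LDA (2.3 equiv), THF, −78 → 0 °C; aq. HCl
Reagents that add atoms: none
Why: Double deprotonation gives the 1,3-diketone dianion, whose terminal methyl carbanion attacks the only ester in a 6-exo-trig Dieckmann-type condensation that the acidic trione product drives to completion.

Step 4
Reactants: 5 (1R,5R)-(+)-β-pinene
Product: 7 (1S,5R)-6,6-dimethylbicyclo[3.1.1]heptan-2-one, via secondary ozonide 6 (not isolated)
Conditions: O3, CH2Cl2, −78 °C; then Me2S, −78 °C → rt
Reagents that add atoms: ozone, [O-][O+]=O
Why: Ozonolysis of the 1,1-disubstituted alkene with reductive work-up should give (−)-nopinone without touching the bridgehead stereocentres or the cyclobutane.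

Step 5
Reactants: 4 3,5-dihydroxy-2,4,4-trimethylcyclohexa-2,5-dien-1-one; 7 (1S,5R)-6,6-dimethylbicyclo[3.1.1]heptan-2-one
Product: 8 2-[(1S,5R)-6,6-dimethylbicyclo[3.1.1]heptan-2-ylidene]-5-hydroxy-4,6,6-trimethylcyclohex-4-ene-1,3-dione (E/Z mixture)
Conditions: TiCl4, pyridine, THF, 0 °C → rt
Reagents that add atoms: none
Why: In this TiCl4/pyridine Knoevenagel condensation only the unsubstituted carbon C-6 of 4 can lose water after aldol addition (addition at the methyl-bearing carbon is reversible and cannot eliminate), and the E/Z ratio of 8 is irrelevant because both isomers give the same radical in step 6.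

Step 6
Reactants: 8 alkylidene trione; 9 5-bromo-2-methylpent-2-ene
Product: 10 (1S,2R,2′R,3′R,5R)-4″-hydroxy-3″,5″,5″,6,6-pentamethyl-3′-(propan-2-yl)dispiro[bicyclo[3.1.1]heptane-2,1′-cyclopentane-2′,1″-cyclohexan]-3″-ene-2″,6″-dione (dione carbon on the gem-dimethyl-bridge face of pinane C-2; iPr cis to C-2″=O and to pinane C-3)
Conditions: 9 (3 equiv), (Me3Si)3SiH (syringe pump), AIBN (cat.), PhH, 80 °C
Reagents that add atoms: none
Why: The silyl radical abstracts bromine from 9; the homoprenyl radical adds to the pinane carbon of the electron-poor C=C of 8 to give the delocalised 1,3-dicarbonyl radical (never a radical or cation at pinane C-2, so the cyclobutane cannot open), this radical closes onto the trisubstituted alkene, and the tertiary radical takes H from the silane, which creates the isopropyl group. The closest known reaction type is the reductive radical [3+2] annulation of but-3-enyl radicals with electron-poor alkenes (Giese addition followed by cyclisation), its second half being the 5-exo closure of 1,3-dicarbonyl radicals familiar from Mn(III) chemistry. The cyclopentane closes in the 5-exo-trig mode. The pinane spiro centre is controlled by the bicycle, since the radical enters anti to the gem-dimethyl bridge as reagents do with nopinone and β-pinene, which leaves the dione carbon on the bridge face. The CH–iPr centre is controlled by a chair-like transition state that holds the alkene terminus on the side of pinane C-3H2 and away from bridgehead C-1, and the dione spiro centre by the same terminus lying over the flat C(=O)–C(Me)=C arm and not over the arm whose CMe2 carries an out-of-plane methyl group; closure of such stabilised radicals is reversible, and both preferences should also be the thermodynamic ones. The step needs addition at the pinane carbon and 5-exo instead of 6-endo closure, which the two carbonyl groups (electrophilic terminus, stabilised adduct radical) and the gem-dimethyl alkene terminus (tertiary radical only on 5-exo attack) secure, while slow addition of the silane keeps hydrogen transfer behind both C–C bond formations.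

Step 7
Reactants: 10 dispiro enol
Product: 11 (1S,2R,2′R,3′R,5R)-4″-methoxy-3″,5″,5″,6,6-pentamethyl-3′-(propan-2-yl)dispiro[bicyclo[3.1.1]heptane-2,1′-cyclopentane-2′,1″-cyclohexan]-3″-ene-2″,6″-dione (CNP0307059.1)
Conditions: Me2SO4, K2CO3, acetone, rt
Reagents that add atoms: dimethyl sulfate, COS(=O)(=O)OC
Why: In this O-alkylation of a cyclic 1,3-dione enolate with a hard electrophile only the C-2″/C-4″ diketone can enolise (C-6″=O lies between two quaternary carbons), and of its two oxygens the one next to the spiro centre is shielded by the cis isopropyl group and the cyclopentane, so methylation should go to the oxygen next to CMe2.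

Compound list
1 | methyl 2-methylpropanoate (methyl isobutyrate) | COC(=O)C(C)C | starting material
2 | methyl 2,2-dimethyl-3-oxopentanoate | CCC(=O)C(C)(C)C(=O)OC | intermediate
3 | methyl 2,2,4-trimethyl-3,5-dioxohexanoate (racemic, enolisable) | CC(=O)C(C)C(=O)C(C)(C)C(=O)OC | intermediate
4 | 3,5-dihydroxy-2,4,4-trimethylcyclohexa-2,5-dien-1-one (dienol of 2,2,4-trimethylcyclohexane-1,3,5-trione) | O=C1C=C(O)C(C)(C)C(O)=C1C | intermediate
5 | (1R,5R)-6,6-dimethyl-2-methylidenebicyclo[3.1.1]heptane, (+)-β-pinene | C=C1CC[C@@H]2C[C@H]1C2(C)C | starting material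
6 | secondary ozonide of 5, (1S,5R)-6,6-dimethylspiro[bicyclo[3.1.1]heptane-2,3′-[1,2,4]trioxolane] (spiro carbon unassigned; not isolated) | C1OC2(OO1)CC[C@@H]1C[C@H]2C1(C)C | intermediate
7 | (1S,5R)-6,6-dimethylbicyclo[3.1.1]heptan-2-one, (−)-nopinone | O=C1CC[C@@H]2C[C@H]1C2(C)C | intermediate
8 | 2-[(1S,5R)-6,6-dimethylbicyclo[3.1.1]heptan-2-ylidene]-5-hydroxy-4,6,6-trimethylcyclohex-4-ene-1,3-dione (E/Z mixture) | OC1=C(C)C(=O)C(=C2CC[C@@H]3C[C@H]2C3(C)C)C(=O)C1(C)C | intermediate
9 | 5-bromo-2-methylpent-2-ene | CC(C)=CCCBr | starting material
10 | (1S,2R,2′R,3′R,5R)-4″-hydroxy-3″,5″,5″,6,6-pentamethyl-3′-(propan-2-yl)dispiro[bicyclo[3.1.1]heptane-2,1′-cyclopentane-2′,1″-cyclohexan]-3″-ene-2″,6″-dione | OC1=C(C)C(=O)[C@@]2(C(=O)C1(C)C)[C@@H](C(C)C)CC[C@@]21CC[C@@H]2C[C@H]1C2(C)C | intermediate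
11 | (1S,2R,2′R,3′R,5R)-4″-methoxy-3″,5″,5″,6,6-pentamethyl-3′-(propan-2-yl)dispiro[bicyclo[3.1.1]heptane-2,1′-cyclopentane-2′,1″-cyclohexan]-3″-ene-2″,6″-dione | COC1=C(C)C(=O)[C@@]2(C(=O)C1(C)C)[C@@H](C(C)C)CC[C@@]21CC[C@@H]2C[C@H]1C2(C)C | target

Total steps: 7. Longest linear sequence: 6 (steps 1, 2, 3, 5, 6, 7).

Steps most likely to fail

Step 6. Hydrogen transfer from the silane (or from the enol O–H) may outrun addition of the alkyl radical to the hindered alkene or the cyclisation of the dione radical. The acceptor may also drift by prototropy to its dienol form, which does not accept radicals. The fallback sets out from 8 and removes the hydride donor: thiyl-radical-catalysed strain-release [3+2] annulation with 2-cyclopropylpropene (PhSSPh cat., AIBN, PhH, hν, 80 °C). The thiyl radical adds to the alkene, the cyclopropylcarbinyl radical opens, and the same addition and 5-exo sequence ends with loss of PhS• instead of hydrogen transfer. This should give the isopropenyl dispiro enol F1, and hydrogenation (H2, Pd/C, EtOAc) returns to the route at 10.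

Step 5. Retro-aldol cleavage may outrun dehydration at the hindered, enolisable ketone, and the trione may be tied up by the Lewis acid. The fallback sets out from 7 and 4 and replaces the condensation by a cross-coupling. Kinetic enolisation and triflation of 7 (LDA, PhNTf2, THF, −78 °C) gives nopinone enol triflate F2. Pd-catalysed α-alkenylation of 4 at its unsubstituted carbon (Pd2(dba)3, XPhos, K3PO4, dioxane, 80 °C) then gives the 2-alkenyl dienol F3. F3 is the prototropic tautomer of 8; it should reach 8 by 1,5-hydrogen shift on heating and comes back to the route at 8 for step 6.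

Step 7. Alkylation may occur at the wrong enol oxygen or at carbon. The fallback sets out from 10 and replaces base-mediated alkylation by reversible, acid-catalysed enol etherification (MeOH, cat. TsOH, 3 Å sieves, 50 °C). Under thermodynamic control both oxygens should funnel to the less congested vinylogous ester, so it comes back at 11; no new compound arises (F0).

Further compounds
F1 | step 6 | (1S,2R,2′R,3′R,5R)-4″-hydroxy-3″,5″,5″,6,6-pentamethyl-3′-(prop-1-en-2-yl)dispiro[bicyclo[3.1.1]heptane-2,1′-cyclopentane-2′,1″-cyclohexan]-3″-ene-2″,6″-dione | OC1=C(C)C(=O)[C@@]2(C(=O)C1(C)C)[C@@H](C(C)=C)CC[C@@]21CC[C@@H]2C[C@H]1C2(C)C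
F2 | step 5 | 6,6-dimethylbicyclo[3.1.1]hept-2-en-2-yl trifluoromethanesulfonate (bridgeheads as in 7) | O=S(=O)(OC1=CC[C@@H]2C[C@H]1C2(C)C)C(F)(F)F
F3 | step 5 | 6-[6,6-dimethylbicyclo[3.1.1]hept-2-en-2-yl]-3,5-dihydroxy-2,4,4-trimethylcyclohexa-2,5-dien-1-one (dienol tautomer of 8; bridgeheads as in 7) | O=C1C(C)=C(O)C(C)(C)C(O)=C1C1=CC[C@@H]2C[C@H]1C2(C)C
F0 | step 7 | none | none
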